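At early times the west run, with the least E of the three earlier flasks, showed 41.4% G but 2.3% Q at 2.50 h. I asked where the rest of the L stood.

| setting | west | south-east | north-west | spring | winter | dawn |
|---|---|---|---|---|---|---|
| L | 0.58 M | 0.58 M | 0.58 M | 0.58 M | 0.58 M | 0.58 M |
| Z | 0.638 M | 0.638 M | 0.638 M | 0.638 M | 0.638 M | 0.638 M |
| E | 13 mM | 28 mM | 59 mM | 15 mM | 30 mM | 60 mM |
| remark | run made earlier | run made earlier | run made earlier |  |  |  |
| time |  |  |  | 2.5 d | 2.5 d | 2.5 d |

- west (time / h: Q / %, G / %): 2.50: 2.3, 41.4; 8.00: 9.7, 63.9; 15.0: 15.6, 70.0; 20.0: 18.4, 71.5; 30.0: 22.4, 72.2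
- south-east (time / h: Q / %, G / %): 2.50: 8.1, 38.9; 5.00: 17.6, 48.6; 8.00: 25.0, 54.1; 15.0: 34.4, 57.2; 30.0: 41.1, 57.1
- north-west (time / h: Q / %, G / %): 2.50: 21.8, 32.2; 5.00: 38.6, 38.7; 8.00: 48.5, 39.8; 15.0: 56.3, 41.1; 30.0: 59.1, 40.6

(readings scatter by 0.3 percentage points)

- candidate steps: L + E -> E + J; E + J <-> D; Z + D -> E + Q; L + Z -> G
- "hardly changes" means that all values lie within two and a half points (for a concentration: within two and a half percent of the largest)

- share of Q in all that became Q or G for spring, winter, dawn, in this order
- how that number moves from the first to the last of them (rises all the way / falls, then rises / rises, then falls / hardly changes / falls all the way)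

I wrote the balance of L, the limiting reagent, since cZ was charged at 1.10 times cL. L stands as L, J, D, Q or G. The north-west run shows that balance closing: Q and G summed to 99.7% at 30.0 h. So the share of Q follows from one ratio s, the L not ending as G over the L ending as G: the share is s/(1+s).

How does s move with E? Dividing s by cE gives b, the split per catalyst, a selectivity factor per unit of E. West gives 29.6 M⁻¹, south-east 26.8 M⁻¹, north-west 24.8 M⁻¹. So b fell by a factor 1.19 while cE rose by 4.54. I took b from the nearest run for each new flask.

Does 60 h close the balance? West had the widest gap at 30.0 h, 5.40%, down from 10.1% at 20.0 h. That is a half-time of 11.1 h, so my estimate for the west gap, carried on to 60 h, was about 0.825%. I charged that gap to spring, which lowers its share by 0.58 percentage points. My shares were 30.2%, 44.6% and 59.8%.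

The forecast gave 30%, 44.3% and 59.5%, below mine, and said the share rises all the way; of the product it wrote: “Q is then whatever remains”.

The flasks gave 29.3%, 44.0% and 59.5%; the share rises all the way.

    L + E → E + J (k = 4.90 M⁻¹ h⁻¹)
    E + J ⇌ D (K = 4.20 M⁻¹, k = 26.0 M⁻¹ h⁻¹)
    Z + D → E + Q (k = 19.0 M⁻¹ h⁻¹)
    L + Z → G (k = 0.470 M⁻¹ h⁻¹)

With G at 40.5% after 25.0 d, dawn has b of 24.5 M⁻¹, beside 24.8 M⁻¹ from the north-west run. Spring, with G at 70.1% after 25.0 d, has b of 28.4 M⁻¹, beside 29.6 M⁻¹ from west. The two steps that take L, reckoned at the charge of Z with E all free, give b of 16.3 M⁻¹, lower than that spring figure for the whole run. In spring, Z stood at 13.3% of its charge after 1.25 d.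

Readings and results were computed on assumed constants; the scatter is artificial.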